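**Plan**

Ring numbering of the target used below: C1 = carbonyl between C2 and C6, C2 = C–OH, C3 = C–CH3, C4 = second carbonyl, C5 = C–H, C6 = C–nonadecyl.

1. Retrosynthesis: the O–H at C2 is traced back to O–CH3; the quinone ring is then contracted by cutting C1–C6 and closing C1–C4, which gives a 4-alkynyl-4-hydroxycyclobut-2-enone.
2. Further cuts: C3–CH3 (methyllithium), C4–C5 (acetylide onto dimethyl squarate) and the C(sp)–CH2 bond of the side chain (acetylide alkylation).
3. Forward: nonadecyl bromide plus acetylide gives henicos-1-yne; the alkyne is added to dimethyl squarate; methyl is introduced with a 1,3-carbonyl transposition; the four-membered ring is expanded thermally to the six-membered quinone ring; O-demethylation ends the route.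
4. Enabling feature: C1–C4 carry the O, O, C, O pattern of a squaric acid derivative, and C5(H)=C6(alkyl) is a terminal alkyne at the right oxidation level, so the alkynylcyclobutenone is an isomer of the quinone.
5. Stereochemistry: the target has no stereocentre; the carbinol centre of the cyclobutenones is racemic and is destroyed in the ring expansion. The only stereochemical issue, the double-bond geometry of the ketene intermediate, is set by torquoselective ring opening.

Key step: step 5

Remark: the target is treated as the 2-hydroxy-1,4-benzoquinone tautomer shown; its 4-hydroxy-1,2-quinone tautomer is the same compound, so no substituent can change place by tautomerism.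

**Route**

Step 1
Reactants: 1 1-bromononadecane; 2 lithium acetylide ethylenediamine complex (LiC≡CH·H2NCH2CH2NH2)
Product: 3 henicos-1-yne
Conditions: DMSO/THF, 5 °C → rt
Reagents that add atoms: none
Why: SN2 alkylation of a metal acetylide, in which the ethylenediamine-complexed lithium acetylide displaces the primary bromide in a dipolar aprotic solvent and should give the terminal alkyne without dialkylation or isomerisation.

Step 2
Reactants: 3 henicos-1-yne; 4 dimethyl squarate (3,4-dimethoxycyclobut-3-ene-1,2-dione)
Product: 7 4-(henicos-1-yn-1-yl)-2,3-dimethoxy-4-(trimethylsilyloxy)cyclobut-2-en-1-one (racemic), via lithium henicos-1-yn-1-ide 5 (not isolated), via lithium alkoxide adduct 6 (not isolated)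
Conditions: n-BuLi, THF, −20 °C; added to 4, THF, −78 °C; TMSCl, −78 → 0 °C
Reagents that add atoms: n-butyllithium, [Li]CCCC (lithium only, in 5 and 6); chlorotrimethylsilane, C[Si](C)(C)Cl
Why: 1,2-addition of an alkynyllithium to one of the two equivalent ketone-like carbonyl groups of the squarate, held at mono-addition by inverse addition at −78 °C, followed by O-silylation of the tertiary lithium alkoxide; the new stereocentre is racemic and is erased later.

Step 3
Reactants: 7 4-(henicos-1-yn-1-yl)-2,3-dimethoxy-4-(trimethylsilyloxy)cyclobut-2-en-1-one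
Product: 10 4-(henicos-1-yn-1-yl)-2-methoxy-3-methyl-4-(trimethylsilyloxy)cyclobut-2-en-1-one (racemic), via lithium alkoxide of the methyl adduct 8 (not isolated), via tertiary trifluoroacetate 9 (not isolated)
Conditions: MeLi, THF, −78 °C; (CF3CO)2O, −78 °C; aq. NaHCO3, −78 °C → rt
Reagents that add atoms: methyllithium, C[Li]; trifluoroacetic anhydride, O=C(OC(=O)C(F)(F)F)C(F)(F)F (atoms only in 9); water, O
Why: 1,2-addition of methyllithium to the remaining vinylogous ester carbonyl, trifluoroacetylation of the new tertiary alkoxide, ionisation to a methoxy-stabilised cyclobutenyl cation and hydrolysis at its methoxy-bearing end amount to a 1,3-carbonyl transposition (the known organolithium addition/acid rearrangement of squarate adducts), and the silyl ether leaves only the methyl-bearing carbinol carbon able to ionise, which places methyl at C3 and methoxy at C2 of the cyclobutenone.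

Step 4
Reactants: 10 4-(henicos-1-yn-1-yl)-2-methoxy-3-methyl-4-(trimethylsilyloxy)cyclobut-2-en-1-one
Product: 11 4-(henicos-1-yn-1-yl)-4-hydroxy-2-methoxy-3-methylcyclobut-2-en-1-one (racemic)
Conditions: 1 M aq. HCl, THF, 0 °C → rt
Reagents that add atoms: none
Why: acid-catalysed hydrolysis of a tertiary trimethylsilyl ether (silyl ether deprotection), under which the carbinol carbon should not ionise because the cation would stand next to the ring carbonyl group.

Step 5
Reactants: 11 4-(henicos-1-yn-1-yl)-4-hydroxy-2-methoxy-3-methylcyclobut-2-en-1-one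
Product: 14 2-methoxy-3-methyl-6-nonadecylcyclohexa-2,5-diene-1,4-dione, via enynylketene 12 (not isolated), via dehydrophenoxyl diradical 13 (not isolated)
Conditions: p-xylene (0.01 M, degassed), Ar, 138 °C (reflux)
Reagents that add atoms: none
Why: On heating, the cyclobutenone should open by conrotatory 4π-electrocyclic cleavage of its C1–C4 bond to the (E)-enynylketene 12, the ketene carbon then bonds to the distal alkyne carbon to give the six-membered diradical 13 (aryl σ-radical beside the C–OH carbon, oxyl radical at the former ketene carbon), and net transfer of the hydroxyl hydrogen to the σ-radical centre delivers the quinone. The closest known reaction type is the Moore rearrangement of 4-alkynyl-4-hydroxycyclobut-2-enones to 1,4-benzoquinones, a ring expansion of a four-membered ring by two atoms to a six-membered ring. The quinone ring is closed by 6-endo-dig attack of the ketene carbon on the alkyne, a diradical cycloaromatisation related to the Myers–Saito cyclisation. No stereocentre is formed, and the racemic carbinol centre of 11 is lost. The step needs the alkynyl group to rotate inward, which the strong outward preference of the donor hydroxyl group secures (torquoselectivity), and six- over five-membered closure, which the unbranched alkyl group on the alkyne terminus secures because it does not stabilise the exocyclic vinyl radical of the 5-exo path. The positions of methoxy, methyl, hydrogen and nonadecyl on the new ring follow directly from the substitution of 11, so no regiochemical choice is left to the step.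

Step 6
Reactants: 14 2-methoxy-3-methyl-6-nonadecylcyclohexa-2,5-diene-1,4-dione
Product: 15 Capiquinone C (2-hydroxy-3-methyl-6-nonadecylcyclohexa-2,5-diene-1,4-dione)
Conditions: 70% aq. HClO4, 1,4-dioxane, rt
Reagents that add atoms: water, O
Why: acid-catalysed addition–elimination at C2 of the 2-methoxy-1,4-quinone (hydrolysis of a vinylogous ester), in which water adds to the methoxy-bearing carbon and methanol leaves, so the hydroxyl group should end exactly where the methoxyl group was.

**Compound list**

1 | 1-bromononadecane | CCCCCCCCCCCCCCCCCCCBr | starting material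
2 | lithium acetylide ethylenediamine complex | [Li]C#C.NCCN | starting material
3 | henicos-1-yne | CCCCCCCCCCCCCCCCCCCC#C | intermediate
4 | dimethyl squarate (3,4-dimethoxycyclobut-3-ene-1,2-dione) | COC1=C(OC)C(=O)C1=O | starting material
5 | lithium henicos-1-yn-1-ide | CCCCCCCCCCCCCCCCCCCC#C[Li] | intermediate
6 | lithium 1-(henicos-1-yn-1-yl)-2,3-dimethoxy-4-oxocyclobut-2-en-1-olate (racemic) | CCCCCCCCCCCCCCCCCCCC#CC1(O[Li])C(OC)=C(OC)C1=O | intermediate
7 | 4-(henicos-1-yn-1-yl)-2,3-dimethoxy-4-(trimethylsilyloxy)cyclobut-2-en-1-one (racemic) | CCCCCCCCCCCCCCCCCCCC#CC1(O[Si](C)(C)C)C(OC)=C(OC)C1=O | intermediate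
8 | lithium 4-(henicos-1-yn-1-yl)-2,3-dimethoxy-1-methyl-4-(trimethylsilyloxy)cyclobut-2-en-1-olate (mixture of diastereomers) | CCCCCCCCCCCCCCCCCCCC#CC1(O[Si](C)(C)C)C(OC)=C(OC)C1(C)O[Li] | intermediate
9 | 4-(henicos-1-yn-1-yl)-2,3-dimethoxy-1-methyl-4-(trimethylsilyloxy)cyclobut-2-en-1-yl trifluoroacetate (mixture of diastereomers) | CCCCCCCCCCCCCCCCCCCC#CC1(O[Si](C)(C)C)C(OC)=C(OC)C1(C)OC(=O)C(F)(F)F | intermediate
10 | 4-(henicos-1-yn-1-yl)-2-methoxy-3-methyl-4-(trimethylsilyloxy)cyclobut-2-en-1-one (racemic) | CCCCCCCCCCCCCCCCCCCC#CC1(O[Si](C)(C)C)C(C)=C(OC)C1=O | intermediate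
11 | 4-(henicos-1-yn-1-yl)-4-hydroxy-2-methoxy-3-methylcyclobut-2-en-1-one (racemic) | CCCCCCCCCCCCCCCCCCCC#CC1(O)C(C)=C(OC)C1=O | intermediate
12 | (3E)-4-hydroxy-2-methoxy-3-methylpentacosa-1,3-dien-5-yn-1-one (enynylketene, alkynyl group cis to the ketene) | CCCCCCCCCCCCCCCCCCCC#C/C(O)=C(/C)C(OC)=C=O | intermediate
13 | 4-hydroxy-2-methoxy-3-methyl-6-nonadecyl-5-dehydrophenoxyl diradical (oxyl radical on the C1 oxygen, σ-radical at C5) | CCCCCCCCCCCCCCCCCCCc1[c]c(O)c(C)c(OC)c1[O] | intermediate
14 | 2-methoxy-3-methyl-6-nonadecylcyclohexa-2,5-diene-1,4-dione | CCCCCCCCCCCCCCCCCCCC1=CC(=O)C(C)=C(OC)C1=O | intermediate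
15 | Capiquinone C (2-hydroxy-3-methyl-6-nonadecylcyclohexa-2,5-diene-1,4-dione) | CCCCCCCCCCCCCCCCCCCC1=CC(=O)C(C)=C(O)C1=O | target

**Step count and risks**

Total step count: 6. Longest linear sequence: 6 steps (1 → 15).

Steps most likely to fail:

Step 3. Methyllithium may add in conjugate fashion to the methoxy-bearing β-carbon with loss of methoxide instead of adding to the carbonyl group. The silyl ether may also be lost during acylation and ionisation, so that either carbinol carbon ionises and the regiochemistry is scrambled. The fallback reverses the order of the two additions and enforces the regiochemistry with a ketal. It sets out from dimethyl squarate 4 and lithium acetylide 5 and comes back to the route at 11. MeLi (THF, −78 °C) with 4 should give, after aqueous work-up, 4-hydroxy-2,3-dimethoxy-4-methylcyclobut-2-en-1-one F1. (CF3CO)2O then converts this to 3-methoxy-4-methylcyclobut-3-ene-1,2-dione F2. The more electrophilic carbonyl of F2 (the one beside the methoxy-bearing carbon, not part of the vinylogous ester) is ketalised with 1,2-bis(trimethylsilyloxy)ethane and catalytic TMSOTf (CH2Cl2, −78 °C) to 3-methoxy-2-methyl-5,8-dioxaspiro[3.4]oct-2-en-1-one F3. Lithium acetylide 5 adds to the only free carbonyl to give 1-(henicos-1-yn-1-yl)-3-methoxy-2-methyl-5,8-dioxaspiro[3.4]oct-2-en-1-ol F4. Dilute aqueous H2SO4 in THF hydrolyses the ketal to 11, so steps 2 to 4 are bypassed.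

Step 5. The diradical may be intercepted by intermolecular hydrogen abstraction and oligomerisation before the hydroxyl hydrogen is transferred, or the ketene may close onto the proximal alkyne carbon to a five-membered ring. The fallback replaces the diradical closure by a closed-shell electrocyclisation. It sets out from silyl ether 10 and comes back to the route at 14. Semihydrogenation (H2, Pd/CaCO3 poisoned with Pb(OAc)2, quinoline, hexane) should give 4-[(1Z)-henicos-1-en-1-yl]-2-methoxy-3-methyl-4-(trimethylsilyloxy)cyclobut-2-en-1-one F5. Heating F5 in toluene at 110 °C should bring about 4π ring opening, 6π-electrocyclisation of the dienylketene and tautomerisation to 2-methoxy-3-methyl-6-nonadecyl-4-(trimethylsilyloxy)phenol F6. Oxidation of F6 with (NH4)2Ce(NO3)6 in MeCN/H2O at 0 °C gives quinone 14.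

Step 6. Water may add at the unsubstituted ring carbon C5 while substitution at the hindered C2 is slow, and the quinone may decompose on long exposure to strong acid. The fallback cleaves the methyl ether at the hydroquinone oxidation level by a Lewis acid instead of by addition–elimination on the quinone. It sets out from 14 and comes back to the route at target 15. Reduction with aqueous Na2S2O4 in EtOAc should give 2-methoxy-3-methyl-6-nonadecylbenzene-1,4-diol F7. BBr3 (CH2Cl2, −78 → 0 °C) cleaves the aryl methyl ether to 3-methyl-6-nonadecylbenzene-1,2,4-triol F8. Oxidation of F8 in air (O2, EtOAc, rt) or with Ag2O gives 15.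

**Further compounds**

F1 | step 3 | 4-hydroxy-2,3-dimethoxy-4-methylcyclobut-2-en-1-one (racemic) | COC1=C(OC)C(C)(O)C1=O
F2 | step 3 | 3-methoxy-4-methylcyclobut-3-ene-1,2-dione | COC1=C(C)C(=O)C1=O
F3 | step 3 | 3-methoxy-2-methyl-5,8-dioxaspiro[3.4]oct-2-en-1-one | COC1=C(C)C(=O)C12OCCO2
F4 | step 3 | 1-(henicos-1-yn-1-yl)-3-methoxy-2-methyl-5,8-dioxaspiro[3.4]oct-2-en-1-ol (racemic) | CCCCCCCCCCCCCCCCCCCC#CC1(O)C(C)=C(OC)C12OCCO2
F5 | step 5 | 4-[(1Z)-henicos-1-en-1-yl]-2-methoxy-3-methyl-4-(trimethylsilyloxy)cyclobut-2-en-1-one (racemic) | CCCCCCCCCCCCCCCCCCC/C=C\C1(O[Si](C)(C)C)C(C)=C(OC)C1=O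
F6 | step 5 | 2-methoxy-3-methyl-6-nonadecyl-4-(trimethylsilyloxy)phenol | CCCCCCCCCCCCCCCCCCCc1cc(O[Si](C)(C)C)c(C)c(OC)c1O
F7 | step 6 | 2-methoxy-3-methyl-6-nonadecylbenzene-1,4-diol | CCCCCCCCCCCCCCCCCCCc1cc(O)c(C)c(OC)c1O
F8 | step 6 | 3-methyl-6-nonadecylbenzene-1,2,4-triol | CCCCCCCCCCCCCCCCCCCc1cc(O)c(C)c(O)c1O
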